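**Retrosynthetic overview**
1. Target acid ⇐ C1 primary alcohol (oxidised last) ⇐ Negishi sp2–sp3 coupling (C8–C9) of the dioxanyl (E)-vinyl iodide 32 with (S)-2-ethylhexylzinc iodide 38.
2. 32 ⇐ propynyl dioxane ⇐ dioxane-6-carbaldehyde 27 (alkyne homologation, methylation, hydrozirconation–iodination) ⇐ glycol cleavage.
3. The only ring, the 1,2-dioxane, is closed once at O–C3: a tertiary C6 peroxide anion displaces a C3 mesylate (inversion). The C6–OO bond comes from perhydrolysis (inversion) of a Sharpless epoxide.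
4. Open chain ⇐ Noyori reduction of a β-keto ester (C3), Masamune homologation, Negishi coupling of a (Z)-3-iodopent-2-enyl ether with an ethyl-branched alkylzinc (C5–C6).
5. Both ethyl-bearing stereocentres ⇐ allyl alcohol by Zr-catalysed asymmetric ethylalumination–iodinolysis, brought to ≥99% ee by lipase-catalysed acetylation.

Assumption: (+)-(NMI)2ZrCl2 gives the S and (−)-(NMI)2ZrCl2 the R iodo alcohol, and the lipase acetylates the R enantiomer faster (iodomethyl as the large group); if the zirconocene sense is the reverse, the two catalyst enantiomers are exchanged between steps 1 and 23.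

**Route**

Step 1
Reactants: 1 prop-2-en-1-ol
Product: 3 (2S)-2-ethyl-3-iodopropan-1-ol (ca. 85% ee), via alkylalane 2 (not isolated)
Conditions: Et3Al (3 equiv), (+)-(NMI)2ZrCl2 [dichlorobis(1-neomenthylindenyl)zirconium, 5 mol%], isobutylaluminoxane, CH2Cl2, 0 → 23 °C; then I2, THF, 0 °C; aq. HCl
Reagents that add atoms: triethylaluminium CC[Al](CC)CC; iodine II
Why: Zr-catalysed asymmetric carboalumination (ZACA) of the aluminium alkoxide adds Et–Al across the alkene, the chiral zirconocene choosing the face and so setting the future ring C4, and iodinolysis converts C–Al into C–I.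

Step 2
Reactants: 3 (2S)-2-ethyl-3-iodopropan-1-ol (ca. 85% ee)
Product: 4 tert-butyl{[(2S)-2-ethyl-3-iodopropyl]oxy}dimethylsilane (≥99% ee)
Conditions: lipase (Burkholderia cepacia lipase), vinyl acetate (0.3 equiv), ClCH2CH2Cl, 23 °C, to ca. 15% conversion; filter off the enzyme; then TBSCl, imidazole, DMAP (cat.), same solution, 23 °C; chromatography
Reagents that add atoms: tert-butyldimethylsilyl chloride CC(C)(C)[Si](C)(C)Cl
Why: Lipase-catalysed kinetic resolution by transesterification acetylates the residual R alcohol much faster (iodomethyl versus ethyl is well discriminated), and silylating the untouched S alcohol in the filtrate gives a silyl ether that separates cleanly from the R acetate and survives zinc insertion and cross-coupling.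

Step 3
Reactants: 5 pent-2-yn-1-ol
Product: 7 (2Z)-3-iodopent-2-en-1-ol, via cyclic alkenylalanate 6 (not isolated)
Conditions: NaAlH2(OCH2CH2OCH3)2, THF, 0 → 23 °C; then I2, THF, −78 → 0 °C
Reagents that add atoms: iodine II
Why: Alkoxide-directed trans-hydroalumination places aluminium on C3 in a five-membered alkoxyalanate, and iodinolysis with retention gives the Z iodoalkene only.

Step 4
Reactants: 7 (2Z)-3-iodopent-2-en-1-ol
Product: 8 1-({[(2Z)-3-iodopent-2-en-1-yl]oxy}methyl)-4-methoxybenzene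
Conditions: NaH, 4-methoxybenzyl chloride, Bu4NI (cat.), THF/DMF, 0 → 23 °C
Reagents that add atoms: 4-methoxybenzyl chloride COc1ccc(CCl)cc1
Why: Williamson etherification gives a PMB ether that is orthogonal to the silyl ethers and is removed oxidatively later.

Step 5
Reactants: 4 tert-butyl{[(2S)-2-ethyl-3-iodopropyl]oxy}dimethylsilane; 8 1-({[(2Z)-3-iodopent-2-en-1-yl]oxy}methyl)-4-methoxybenzene
Product: 10 tert-butyl({(2R,4Z)-2,4-diethyl-6-[(4-methoxyphenyl)methoxy]hex-4-en-1-yl}oxy)dimethylsilane, via alkylzinc iodide 9 (not isolated)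
Conditions: 4, Zn dust (activated: BrCH2CH2Br, TMSCl), DMA, 40 °C; then 8, Pd(PPh3)4 (5 mol%), THF, 23 → 45 °C
Reagents that add atoms: none
Why: Zinc insertion into the primary C–I bond and Pd-catalysed Negishi sp3–sp2 coupling form C5–C6 with retention of the Z geometry and without touching the β-stereocentre.

Step 6
Reactants: 10 tert-butyl({(2R,4Z)-2,4-diethyl-6-[(4-methoxyphenyl)methoxy]hex-4-en-1-yl}oxy)dimethylsilane
Product: 11 (2R,4Z)-2,4-diethyl-6-[(4-methoxyphenyl)methoxy]hex-4-en-1-ol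
Conditions: TBAF, THF, 0 → 23 °C
Reagents that add atoms: none
Why: Fluoride desilylation frees the primary alcohol while the PMB ether stays.

Step 7
Reactants: 11 (2R,4Z)-2,4-diethyl-6-[(4-methoxyphenyl)methoxy]hex-4-en-1-ol
Product: 13 (2R,4Z)-2,4-diethyl-6-[(4-methoxyphenyl)methoxy]hex-4-enoic acid, via aldehyde 12 (not isolated)
Conditions: TEMPO (20 mol%), PhI(OAc)2 (2.2 equiv), MeCN/H2O 1:1, 23 °C
Reagents that add atoms: water O
Why: TEMPO/PhI(OAc)2 oxidation takes the alcohol through the aldehyde hydrate to the acid under near-neutral conditions that do not epimerise C4 or harm the alkene and PMB ether.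

Step 8
Reactants: 13 (2R,4Z)-2,4-diethyl-6-[(4-methoxyphenyl)methoxy]hex-4-enoic acid
Product: 15 methyl (4R,6Z)-4,6-diethyl-8-[(4-methoxyphenyl)methoxy]-3-oxooct-6-enoate, via acyl imidazole 14 (not isolated)
Conditions: CDI, THF, 23 °C; then KO2CCH2CO2Me, MgCl2, Et3N, THF, 23 → 45 °C; aq. citric acid
Reagents that add atoms: potassium methyl malonate COC(=O)CC(=O)[O-].[K+]
Why: Masamune–Brooks homologation, in which the acyl imidazolide C-acylates the magnesium malonate and decarboxylation gives the β-keto ester without enolising the α-stereocentre.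

Step 9
Reactants: 15 methyl (4R,6Z)-4,6-diethyl-8-[(4-methoxyphenyl)methoxy]-3-oxooct-6-enoate
Product: 16 methyl (3S,4R,6Z)-4,6-diethyl-3-hydroxy-8-[(4-methoxyphenyl)methoxy]oct-6-enoate
Conditions: RuCl2[(R)-BINAP] (1 mol%), H2 (10 atm), MeOH, 50 °C
Reagents that add atoms: none
Why: Noyori asymmetric hydrogenation of the chelated β-keto ester is catalyst-controlled, (R)-BINAP giving the 3S carbinol (the same facial sense that gives (R)-3-hydroxybutanoate, the descriptor changing because the branched C4 outranks CH2CO2Me), and the isolated trisubstituted alkene and PMB ether are inert.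

Step 10
Reactants: 16 methyl (3S,4R,6Z)-4,6-diethyl-3-hydroxy-8-[(4-methoxyphenyl)methoxy]oct-6-enoate
Product: 17 (3S,4R,6Z)-4,6-diethyl-8-[(4-methoxyphenyl)methoxy]oct-6-ene-1,3-diol
Conditions: LiBH4, THF, MeOH (2 equiv), 0 → 23 °C
Reagents that add atoms: none
Why: Borohydride reduction of the ester removes the carbonyl that would otherwise make a C3 leaving group eliminate.

Step 11
Reactants: 17 (3S,4R,6Z)-4,6-diethyl-8-[(4-methoxyphenyl)methoxy]oct-6-ene-1,3-diol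
Product: 18 (3S,4R,6Z)-1-{[tert-butyl(diphenyl)silyl]oxy}-4,6-diethyl-8-[(4-methoxyphenyl)methoxy]oct-6-en-3-ol
Conditions: TBDPSCl (1.05 equiv), imidazole, CH2Cl2, 0 °C
Reagents that add atoms: tert-butyldiphenylsilyl chloride CC(C)(C)[Si](Cl)(c1ccccc1)c1ccccc1
Why: The bulky silyl chloride reacts selectively at the primary hydroxyl over the hindered secondary one.

Step 12
Reactants: 18 (3S,4R,6Z)-1-{[tert-butyl(diphenyl)silyl]oxy}-4,6-diethyl-8-[(4-methoxyphenyl)methoxy]oct-6-en-3-ol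
Product: 19 (3S,4R,6Z)-1-{[tert-butyl(diphenyl)silyl]oxy}-4,6-diethyl-8-[(4-methoxyphenyl)methoxy]oct-6-en-3-yl methanesulfonate
Conditions: MsCl, Et3N, CH2Cl2, 0 °C
Reagents that add atoms: methanesulfonyl chloride CS(=O)(=O)Cl
Why: O-Sulfonylation with retention installs the C3 leaving group for the later SN2 ring closure.

Step 13
Reactants: 19 (3S,4R,6Z)-1-{[tert-butyl(diphenyl)silyl]oxy}-4,6-diethyl-8-[(4-methoxyphenyl)methoxy]oct-6-en-3-yl methanesulfonate
Product: 20 (3S,4R,6Z)-1-{[tert-butyl(diphenyl)silyl]oxy}-4,6-diethyl-8-hydroxyoct-6-en-3-yl methanesulfonate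
Conditions: DDQ, CH2Cl2/pH 7 buffer 10:1, 0 °C
Reagents that add atoms: none
Why: Oxidative PMB cleavage frees the allylic alcohol under neutral conditions that leave the mesylate and silyl ether alone.

Step 14
Reactants: 20 (3S,4R,6Z)-1-{[tert-butyl(diphenyl)silyl]oxy}-4,6-diethyl-8-hydroxyoct-6-en-3-yl methanesulfonate
Product: 21 (3S,4R)-1-{[tert-butyl(diphenyl)silyl]oxy}-4-ethyl-5-[(2R,3S)-2-ethyl-3-(hydroxymethyl)oxiran-2-yl]pentan-3-yl methanesulfonate
Conditions: Ti(OiPr)4 (10 mol%), L-(+)-diethyl tartrate (12 mol%), t-BuOOH, 4 Å molecular sieves, CH2Cl2, −20 °C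
Reagents that add atoms: tert-butyl hydroperoxide CC(C)(C)OO
Why: Katsuki–Sharpless asymmetric epoxidation is reagent-controlled, and on this nerol-type Z allylic alcohol L-(+)-tartrate gives the (2R,3S)-epoxide, that is R at the future C6.

Step 15
Reactants: 21 (3S,4R)-1-{[tert-butyl(diphenyl)silyl]oxy}-4-ethyl-5-[(2R,3S)-2-ethyl-3-(hydroxymethyl)oxiran-2-yl]pentan-3-yl methanesulfonate
Product: 22 (3S,4R,6S,7S)-1-{[tert-butyl(diphenyl)silyl]oxy}-4,6-diethyl-6-hydroperoxy-7,8-dihydroxyoctan-3-yl methanesulfonate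
Conditions: anhydrous H2O2 in Et2O (excess), H3PMo12O40 (5 mol%), Et2O, 0 → 23 °C
Reagents that add atoms: hydrogen peroxide OO
Why: Acid-catalysed perhydrolysis opens the epoxide at the tertiary carbon from the face opposite the epoxide oxygen (borderline SN2, inversion), turning the R epoxide carbon into the 6S hydroperoxide carbon.

Step 16
Reactants: 22 (3S,4R,6S,7S)-1-{[tert-butyl(diphenyl)silyl]oxy}-4,6-diethyl-6-hydroperoxy-7,8-dihydroxyoctan-3-yl methanesulfonate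
Product: 23 (3S,4R,6S,7S)-1-{[tert-butyl(diphenyl)silyl]oxy}-4,6-diethyl-7,8-bis[(triethylsilyl)oxy]-6-[(triethylsilyl)peroxy]octan-3-yl methanesulfonate
Conditions: Et3SiOTf (3.6 equiv), 2,6-lutidine, CH2Cl2, −78 → −40 °C
Reagents that add atoms: triethylsilyl trifluoromethanesulfonate CC[Si](CC)(CC)OS(=O)(=O)C(F)(F)F
Why: Silylation masks the glycol, so no alkoxide next to the peroxide can trigger Grob-type C–C cleavage, and stores the hydroperoxide as a fluoride-labile silyl peroxide.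

Step 17
Reactants: 23 (3S,4R,6S,7S)-1-{[tert-butyl(diphenyl)silyl]oxy}-4,6-diethyl-7,8-bis[(triethylsilyl)oxy]-6-[(triethylsilyl)peroxy]octan-3-yl methanesulfonate
Product: 25 tert-butyl(2-{(3R,4R,6S)-6-[(1S)-1,2-bis(triethylsilyloxy)ethyl]-4,6-diethyl-1,2-dioxan-3-yl}ethoxy)diphenylsilane, via hydroperoxide 24 (not isolated)
Conditions: TBAF (1.2 equiv), THF, −40 → 0 °C
Reagents that add atoms: none
Why: Fluoride cleaves the Si–OO bond first, and the tertiary peroxide anion displaces the C3 mesylate in a 6-exo-tet intramolecular SN2 (Williamson-type peroxide alkylation) with inversion, giving 3R cis to the C4 ethyl and closing the only ring.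

Step 18
Reactants: 25 tert-butyl(2-{(3R,4R,6S)-6-[(1S)-1,2-bis(triethylsilyloxy)ethyl]-4,6-diethyl-1,2-dioxan-3-yl}ethoxy)diphenylsilane
Product: 26 (1S)-1-[(3R,4R,6S)-3-(2-{[tert-butyl(diphenyl)silyl]oxy}ethyl)-4,6-diethyl-1,2-dioxan-6-yl]ethane-1,2-diol
Conditions: AcOH/THF/H2O 3:1:1, 23 °C
Reagents that add atoms: none
Why: Mild acid hydrolysis removes the triethylsilyl ethers while the primary TBDPS ether and the peroxide are stable.

Step 19
Reactants: 26 (1S)-1-[(3R,4R,6S)-3-(2-{[tert-butyl(diphenyl)silyl]oxy}ethyl)-4,6-diethyl-1,2-dioxan-6-yl]ethane-1,2-diol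
Product: 27 (3R,4R,6S)-3-(2-{[tert-butyl(diphenyl)silyl]oxy}ethyl)-4,6-diethyl-1,2-dioxane-6-carbaldehyde
Conditions: NaIO4, THF/pH 7 buffer, 0 °C
Reagents that add atoms: none
Why: Malaprade glycol cleavage under neutral conditions gives the non-enolisable aldehyde on the quaternary C6 without touching the O–O bond.

Step 20
Reactants: 27 (3R,4R,6S)-3-(2-{[tert-butyl(diphenyl)silyl]oxy}ethyl)-4,6-diethyl-1,2-dioxane-6-carbaldehyde
Product: 28 tert-butyl{2-[(3R,4R,6S)-4,6-diethyl-6-ethynyl-1,2-dioxan-3-yl]ethoxy}diphenylsilane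
Conditions: dimethyl (1-diazo-2-oxopropyl)phosphonate, K2CO3, MeOH, 0 → 23 °C
Reagents that add atoms: dimethyl (1-diazo-2-oxopropyl)phosphonate CC(=O)C(=[N+]=[N-])P(=O)(OC)OC
Why: Seyferth–Gilbert homologation with the Ohira–Bestmann reagent converts the aldehyde into the terminal alkyne under mild carbonate conditions.

Step 21
Reactants: 28 tert-butyl{2-[(3R,4R,6S)-4,6-diethyl-6-ethynyl-1,2-dioxan-3-yl]ethoxy}diphenylsilane
Product: 30 tert-butyl{2-[(3R,4R,6S)-4,6-diethyl-6-(prop-1-yn-1-yl)-1,2-dioxan-3-yl]ethoxy}diphenylsilane, via lithium acetylide 29 (not isolated)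
Conditions: LiN(iPr)2, THF, −78 °C; then MeI, DMPU, −78 → 0 °C
Reagents that add atoms: iodomethane CI
Why: Acetylide alkylation, where the hindered amide base deprotonates only the alkyne C–H at low temperature and avoids nucleophilic attack on the O–O bond.

Step 22
Reactants: 30 tert-butyl{2-[(3R,4R,6S)-4,6-diethyl-6-(prop-1-yn-1-yl)-1,2-dioxan-3-yl]ethoxy}diphenylsilane
Product: 32 tert-butyl(2-{(3R,4R,6S)-4,6-diethyl-6-[(1E)-2-iodoprop-1-en-1-yl]-1,2-dioxan-3-yl}ethoxy)diphenylsilane, via vinylzirconocene 31 (not isolated)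
Conditions: Cp2Zr(H)Cl (1.5 equiv), THF, 23 °C, dark; then I2, THF, 0 °C
Reagents that add atoms: iodine II
Why: Schwartz hydrozirconation adds Zr–H syn with zirconium on the less hindered methyl-bearing carbon, and iodinolysis with retention gives the E vinyl iodide with methyl cis to the dioxane carbon.

Step 23
Reactants: 1 prop-2-en-1-ol
Product: 34 (2R)-2-ethyl-3-iodopropan-1-ol (ca. 85% ee), via alkylalane 33 (not isolated)
Conditions: Et3Al (3 equiv), (−)-(NMI)2ZrCl2 (5 mol%), isobutylaluminoxane, CH2Cl2, 0 → 23 °C; then I2, THF, 0 °C; aq. HCl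
Reagents that add atoms: triethylaluminium CC[Al](CC)CC; iodine II
Why: The same ZACA ethylalumination–iodinolysis with the enantiomeric zirconocene sets the side-chain stereocentre.

Step 24
Reactants: 34 (2R)-2-ethyl-3-iodopropan-1-ol (ca. 85% ee)
Product: 35 (2R)-2-ethyl-3-iodopropyl acetate (≥99% ee)
Conditions: lipase (Burkholderia cepacia lipase), vinyl acetate, ClCH2CH2Cl, 23 °C, to ca. 85% conversion; chromatography
Reagents that add atoms: vinyl acetate CC(=O)OC=C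
Why: Lipase-catalysed enantioselective acetylation collects the fast-reacting R alcohol as its acetate and leaves the S impurity behind as alcohol.

Step 25
Reactants: 35 (2R)-2-ethyl-3-iodopropyl acetate
Product: 36 (2S)-2-ethylhexan-1-ol
Conditions: n-PrMgCl (4.5 equiv), Li2CuCl4 (5 mol%), THF, −20 → 0 °C; aq. NH4Cl
Reagents that add atoms: n-propylmagnesium chloride CCC[Mg]Cl
Why: Copper-catalysed (Kochi-type) sp3–sp3 coupling at the primary iodide makes the butyl arm, excess Grignard removes the acetate, and the stereocentre is not involved (the descriptor changes only by priority).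

Step 26
Reactants: 36 (2S)-2-ethylhexan-1-ol
Product: 37 (3S)-3-(iodomethyl)heptane
Conditions: I2, PPh3, imidazole, CH2Cl2, 0 → 23 °C
Reagents that add atoms: iodine II
Why: Appel-type iodination of the primary alcohol, with the β-stereocentre untouched.

Step 27
Reactants: 37 (3S)-3-(iodomethyl)heptane; 32 tert-butyl(2-{(3R,4R,6S)-4,6-diethyl-6-[(1E)-2-iodoprop-1-en-1-yl]-1,2-dioxan-3-yl}ethoxy)diphenylsilane
Product: 39 tert-butyl(2-{(3R,4R,6S)-4,6-diethyl-6-[(1E,4S)-4-ethyl-2-methyloct-1-en-1-yl]-1,2-dioxan-3-yl}ethoxy)diphenylsilane, via alkylzinc iodide 38 (not isolated)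
Conditions: 37, Zn dust (activated), DMA, 40 °C, decant from excess Zn; then 32, PdCl2(dppf) (5 mol%), THF/DMA, 23 °C
Reagents that add atoms: none
Why: Negishi sp3–sp2 coupling proceeds with retention at the vinyl iodide to give the E trisubstituted alkene, and the mild alkylzinc halide at room temperature spares the dialkyl peroxide.

Step 28
Reactants: 39 tert-butyl(2-{(3R,4R,6S)-4,6-diethyl-6-[(1E,4S)-4-ethyl-2-methyloct-1-en-1-yl]-1,2-dioxan-3-yl}ethoxy)diphenylsilane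
Product: 40 2-{(3R,4R,6S)-4,6-diethyl-6-[(1E,4S)-4-ethyl-2-methyloct-1-en-1-yl]-1,2-dioxan-3-yl}ethan-1-ol
Conditions: TBAF, AcOH (1:1), THF, 0 → 23 °C
Reagents that add atoms: none
Why: Buffered fluoride desilylation frees the primary alcohol without base-induced peroxide chemistry.

Step 29
Reactants: 40 2-{(3R,4R,6S)-4,6-diethyl-6-[(1E,4S)-4-ethyl-2-methyloct-1-en-1-yl]-1,2-dioxan-3-yl}ethan-1-ol
Product: 42 2-{(3R,4R,6S)-4,6-diethyl-6-[(1E,4S)-4-ethyl-2-methyloct-1-en-1-yl]-1,2-dioxan-3-yl}acetic acid, via aldehyde 41 (not isolated)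
Conditions: TEMPO (20 mol%), PhI(OAc)2 (2.5 equiv), MeCN/pH 7 buffer 1:1, 0 → 23 °C
Reagents that add atoms: water O
Why: TEMPO/PhI(OAc)2 oxidation to the acid under buffered conditions, so the transient β-peroxy aldehyde is hydrated and oxidised on before it can undergo retro-Michael ring opening.

**Compound list** (dioxane locants follow the target: C3 carries the two-carbon arm, C4 and C6 the ethyl groups)

1 | prop-2-en-1-ol (allyl alcohol) | C=CCO | starting material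
2 | diethyl{[(2S)-3-(diethylalumanyl)-2-ethylpropyl]oxy}alumane (not isolated) | CC[Al](CC)C[C@@H](CC)CO[Al](CC)CC | intermediate
3 | (2S)-2-ethyl-3-iodopropan-1-ol | IC[C@@H](CC)CO | intermediate
4 | tert-butyl{[(2S)-2-ethyl-3-iodopropyl]oxy}dimethylsilane | IC[C@@H](CC)CO[Si](C)(C)C(C)(C)C | intermediate
5 | pent-2-yn-1-ol | CCC#CCO | starting material
6 | sodium 3-ethyl-2,2-bis(2-methoxyethoxy)-2,5-dihydro-1,2-oxaluminol-2-uide, cyclic Z-alkenylalanate (not isolated) | CCC1=CCO[Al-]1(OCCOC)OCCOC.[Na+] | intermediate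
7 | (2Z)-3-iodopent-2-en-1-ol | CC/C(I)=C/CO | intermediate
8 | 1-({[(2Z)-3-iodopent-2-en-1-yl]oxy}methyl)-4-methoxybenzene | CC/C(I)=C/COCc1ccc(OC)cc1 | intermediate
9 | [(2S)-3-{[tert-butyl(dimethyl)silyl]oxy}-2-ethylpropyl](iodo)zinc (not isolated) | I[Zn]C[C@@H](CC)CO[Si](C)(C)C(C)(C)C | intermediate
10 | tert-butyl({(2R,4Z)-2,4-diethyl-6-[(4-methoxyphenyl)methoxy]hex-4-en-1-yl}oxy)dimethylsilane | CC/C(C[C@@H](CC)CO[Si](C)(C)C(C)(C)C)=C/COCc1ccc(OC)cc1 | intermediate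
11 | (2R,4Z)-2,4-diethyl-6-[(4-methoxyphenyl)methoxy]hex-4-en-1-ol | CC/C(C[C@@H](CC)CO)=C/COCc1ccc(OC)cc1 | intermediate
12 | (2R,4Z)-2,4-diethyl-6-[(4-methoxyphenyl)methoxy]hex-4-enal (not isolated) | CC/C(C[C@@H](CC)C=O)=C/COCc1ccc(OC)cc1 | intermediate
13 | (2R,4Z)-2,4-diethyl-6-[(4-methoxyphenyl)methoxy]hex-4-enoic acid | CC/C(C[C@@H](CC)C(=O)O)=C/COCc1ccc(OC)cc1 | intermediate
14 | 1-{(2R,4Z)-2,4-diethyl-6-[(4-methoxyphenyl)methoxy]hex-4-enoyl}-1H-imidazole (not isolated) | CC/C(C[C@@H](CC)C(=O)n1ccnc1)=C/COCc1ccc(OC)cc1 | intermediate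
15 | methyl (4R,6Z)-4,6-diethyl-8-[(4-methoxyphenyl)methoxy]-3-oxooct-6-enoate | CC/C(C[C@@H](CC)C(=O)CC(=O)OC)=C/COCc1ccc(OC)cc1 | intermediate
16 | methyl (3S,4R,6Z)-4,6-diethyl-3-hydroxy-8-[(4-methoxyphenyl)methoxy]oct-6-enoate | CC/C(C[C@@H](CC)[C@@H](O)CC(=O)OC)=C/COCc1ccc(OC)cc1 | intermediate
17 | (3S,4R,6Z)-4,6-diethyl-8-[(4-methoxyphenyl)methoxy]oct-6-ene-1,3-diol | CC/C(C[C@@H](CC)[C@@H](O)CCO)=C/COCc1ccc(OC)cc1 | intermediate
18 | (3S,4R,6Z)-1-{[tert-butyl(diphenyl)silyl]oxy}-4,6-diethyl-8-[(4-methoxyphenyl)methoxy]oct-6-en-3-ol | CC/C(C[C@@H](CC)[C@@H](O)CCO[Si](c1ccccc1)(c1ccccc1)C(C)(C)C)=C/COCc1ccc(OC)cc1 | intermediate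
19 | (3S,4R,6Z)-1-{[tert-butyl(diphenyl)silyl]oxy}-4,6-diethyl-8-[(4-methoxyphenyl)methoxy]oct-6-en-3-yl methanesulfonate | CC/C(C[C@@H](CC)[C@@H](OS(C)(=O)=O)CCO[Si](c1ccccc1)(c1ccccc1)C(C)(C)C)=C/COCc1ccc(OC)cc1 | intermediate
20 | (3S,4R,6Z)-1-{[tert-butyl(diphenyl)silyl]oxy}-4,6-diethyl-8-hydroxyoct-6-en-3-yl methanesulfonate | CC/C(C[C@@H](CC)[C@@H](OS(C)(=O)=O)CCO[Si](c1ccccc1)(c1ccccc1)C(C)(C)C)=C/CO | intermediate
21 | (3S,4R)-1-{[tert-butyl(diphenyl)silyl]oxy}-4-ethyl-5-[(2R,3S)-2-ethyl-3-(hydroxymethyl)oxiran-2-yl]pentan-3-yl methanesulfonate | OC[C@@H]1O[C@]1(CC)C[C@@H](CC)[C@@H](OS(C)(=O)=O)CCO[Si](c1ccccc1)(c1ccccc1)C(C)(C)C | intermediate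
22 | (3S,4R,6S,7S)-1-{[tert-butyl(diphenyl)silyl]oxy}-4,6-diethyl-6-hydroperoxy-7,8-dihydroxyoctan-3-yl methanesulfonate | OC[C@H](O)[C@](OO)(CC)C[C@@H](CC)[C@@H](OS(C)(=O)=O)CCO[Si](c1ccccc1)(c1ccccc1)C(C)(C)C | intermediate
23 | (3S,4R,6S,7S)-1-{[tert-butyl(diphenyl)silyl]oxy}-4,6-diethyl-7,8-bis[(triethylsilyl)oxy]-6-[(triethylsilyl)peroxy]octan-3-yl methanesulfonate | CC[Si](CC)(CC)OC[C@H](O[Si](CC)(CC)CC)[C@](OO[Si](CC)(CC)CC)(CC)C[C@@H](CC)[C@@H](OS(C)(=O)=O)CCO[Si](c1ccccc1)(c1ccccc1)C(C)(C)C | intermediate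
24 | (3S,4R,6S,7S)-1-{[tert-butyl(diphenyl)silyl]oxy}-4,6-diethyl-6-hydroperoxy-7,8-bis[(triethylsilyl)oxy]octan-3-yl methanesulfonate, formed as its tetrabutylammonium peroxide (not isolated) | CC[Si](CC)(CC)OC[C@H](O[Si](CC)(CC)CC)[C@](OO)(CC)C[C@@H](CC)[C@@H](OS(C)(=O)=O)CCO[Si](c1ccccc1)(c1ccccc1)C(C)(C)C | intermediate
25 | tert-butyl(2-{(3R,4R,6S)-6-[(1S)-1,2-bis(triethylsilyloxy)ethyl]-4,6-diethyl-1,2-dioxan-3-yl}ethoxy)diphenylsilane | CC[Si](CC)(CC)OC[C@H](O[Si](CC)(CC)CC)[C@]1(CC)C[C@@H](CC)[C@@H](CCO[Si](c2ccccc2)(c2ccccc2)C(C)(C)C)OO1 | intermediate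
26 | (1S)-1-[(3R,4R,6S)-3-(2-{[tert-butyl(diphenyl)silyl]oxy}ethyl)-4,6-diethyl-1,2-dioxan-6-yl]ethane-1,2-diol | OC[C@H](O)[C@]1(CC)C[C@@H](CC)[C@@H](CCO[Si](c2ccccc2)(c2ccccc2)C(C)(C)C)OO1 | intermediate
27 | (3R,4R,6S)-3-(2-{[tert-butyl(diphenyl)silyl]oxy}ethyl)-4,6-diethyl-1,2-dioxane-6-carbaldehyde | O=C[C@]1(CC)C[C@@H](CC)[C@@H](CCO[Si](c2ccccc2)(c2ccccc2)C(C)(C)C)OO1 | intermediate
28 | tert-butyl{2-[(3R,4R,6S)-4,6-diethyl-6-ethynyl-1,2-dioxan-3-yl]ethoxy}diphenylsilane | C#C[C@]1(CC)C[C@@H](CC)[C@@H](CCO[Si](c2ccccc2)(c2ccccc2)C(C)(C)C)OO1 | intermediate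
29 | lithium acetylide of 28 (not isolated) | [Li]C#C[C@]1(CC)C[C@@H](CC)[C@@H](CCO[Si](c2ccccc2)(c2ccccc2)C(C)(C)C)OO1 | intermediate
30 | tert-butyl{2-[(3R,4R,6S)-4,6-diethyl-6-(prop-1-yn-1-yl)-1,2-dioxan-3-yl]ethoxy}diphenylsilane | CC#C[C@]1(CC)C[C@@H](CC)[C@@H](CCO[Si](c2ccccc2)(c2ccccc2)C(C)(C)C)OO1 | intermediate
31 | chlorobis(cyclopentadienyl){(1E)-1-[(3R,4R,6S)-3-(2-{[tert-butyl(diphenyl)silyl]oxy}ethyl)-4,6-diethyl-1,2-dioxan-6-yl]prop-1-en-2-yl}zirconium (not isolated) | Cl[Zr](C1C=CC=C1)(C1C=CC=C1)/C(C)=C/[C@]2(CC)C[C@@H](CC)[C@@H](CCO[Si](c3ccccc3)(c3ccccc3)C(C)(C)C)OO2 | intermediate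
32 | tert-butyl(2-{(3R,4R,6S)-4,6-diethyl-6-[(1E)-2-iodoprop-1-en-1-yl]-1,2-dioxan-3-yl}ethoxy)diphenylsilane | I/C(C)=C/[C@]1(CC)C[C@@H](CC)[C@@H](CCO[Si](c2ccccc2)(c2ccccc2)C(C)(C)C)OO1 | intermediate
33 | diethyl{[(2R)-3-(diethylalumanyl)-2-ethylpropyl]oxy}alumane (not isolated) | CC[Al](CC)C[C@H](CC)CO[Al](CC)CC | intermediate
34 | (2R)-2-ethyl-3-iodopropan-1-ol | IC[C@H](CC)CO | intermediate
35 | (2R)-2-ethyl-3-iodopropyl acetate | IC[C@H](CC)COC(C)=O | intermediate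
36 | (2S)-2-ethylhexan-1-ol | CCCC[C@H](CC)CO | intermediate
37 | (3S)-3-(iodomethyl)heptane | CCCC[C@H](CC)CI | intermediate
38 | [(2S)-2-ethylhexyl](iodo)zinc (not isolated) | CCCC[C@H](CC)C[Zn]I | intermediate
39 | tert-butyl(2-{(3R,4R,6S)-4,6-diethyl-6-[(1E,4S)-4-ethyl-2-methyloct-1-en-1-yl]-1,2-dioxan-3-yl}ethoxy)diphenylsilane | CCCC[C@H](CC)C/C(C)=C/[C@]1(CC)C[C@@H](CC)[C@@H](CCO[Si](c2ccccc2)(c2ccccc2)C(C)(C)C)OO1 | intermediate
40 | 2-{(3R,4R,6S)-4,6-diethyl-6-[(1E,4S)-4-ethyl-2-methyloct-1-en-1-yl]-1,2-dioxan-3-yl}ethan-1-ol | CCCC[C@H](CC)C/C(C)=C/[C@]1(CC)C[C@@H](CC)[C@@H](CCO)OO1 | intermediate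
41 | {(3R,4R,6S)-4,6-diethyl-6-[(1E,4S)-4-ethyl-2-methyloct-1-en-1-yl]-1,2-dioxan-3-yl}acetaldehyde (not isolated) | CCCC[C@H](CC)C/C(C)=C/[C@]1(CC)C[C@@H](CC)[C@@H](CC=O)OO1 | intermediate
42 | 2-{(3R,4R,6S)-4,6-diethyl-6-[(1E,4S)-4-ethyl-2-methyloct-1-en-1-yl]-1,2-dioxan-3-yl}acetic acid | CCCC[C@H](CC)C/C(C)=C/[C@]1(CC)C[C@@H](CC)[C@@H](CC(=O)O)OO1 | target

**Step count and risks**

Total steps: 29. Longest linear sequence: 23 steps (1–2, 5–22, 27–29).

Steps most likely to fail: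

Step 15 (perhydrolysis). The tertiary epoxide may rearrange or open with partial loss of stereochemical integrity under acid. The fallback sets out from 20 and comes back at 26, reversing the order of the two C–O bond formations. The mesylate of 20 is displaced first by 2-methoxyprop-2-yl hydroperoxide (CsOH·H2O, DMF, 0 °C, SN2 with inversion) to give the C3 peroxyketal allylic alcohol F1. Sharpless epoxidation as in step 14 gives the peroxyketal epoxy alcohol F2. Camphorsulfonic acid in wet CH2Cl2 then frees the secondary hydroperoxide, which opens the epoxide intramolecularly at the tertiary carbon (6-exo, inversion) to give diol 26.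

Step 17 (ring closure). Elimination of the hindered mesylate, or silyl migration followed by fragmentation next to the peroxide anion, can compete with the SN2. The fallback sets out from 22 and comes back at 27. 2-Methoxypropene with PPTS turns the glycol into an acetonide and the hydroperoxide into its peroxyketal, the doubly masked mesylate F3. AcOH/THF/H2O at 0 °C releases only the hydroperoxide to give the acetonide hydroperoxide F4. Cs2CO3 in DMF closes the ring by the same SN2, now with a non-migrating, non-ionisable neighbour, to give the acetonide dioxane F5. H5IO6 in EtOAc unmasks and cleaves the glycol to aldehyde 27.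

Step 22 (hydrozirconation–iodination beside the peroxide). The zirconium hydride may attack the O–O bond, and steps 20 and 21 also expose the peroxide to base. The fallback sets out from 27 and comes back at 39, avoiding the alkyne altogether. PPh3/BrCCl3 (MeCN, 0 °C) gives the 1,1-dichloroalkene F6. Trans-selective Pd-catalysed alkylation with zinc reagent 38 (PdCl2(DPEphos), THF/DMF) gives the (Z)-chloroalkene F7. MeZnCl with Pd(PtBu3)2 then replaces the remaining chloride with retention to give 39.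

**Further compounds**

F1 | step 15 | (2Z,5R,6R)-8-{[tert-butyl(diphenyl)silyl]oxy}-3,5-diethyl-6-[(2-methoxypropan-2-yl)peroxy]oct-2-en-1-ol | CC/C(C[C@@H](CC)[C@@H](CCO[Si](c1ccccc1)(c1ccccc1)C(C)(C)C)OOC(C)(C)OC)=C/CO
F2 | step 15 | [(2S,3R)-3-{(2R,3R)-5-{[tert-butyl(diphenyl)silyl]oxy}-2-ethyl-3-[(2-methoxypropan-2-yl)peroxy]pentyl}-3-ethyloxiran-2-yl]methanol | OC[C@@H]1O[C@]1(CC)C[C@@H](CC)[C@@H](CCO[Si](c1ccccc1)(c1ccccc1)C(C)(C)C)OOC(C)(C)OC
F3 | step 17 | (3S,4R,6S)-1-{[tert-butyl(diphenyl)silyl]oxy}-6-[(4S)-2,2-dimethyl-1,3-dioxolan-4-yl]-4-ethyl-6-[(2-methoxypropan-2-yl)peroxy]octan-3-yl methanesulfonate | CC1(C)OC[C@H](O1)[C@](OOC(C)(C)OC)(CC)C[C@@H](CC)[C@@H](OS(C)(=O)=O)CCO[Si](c1ccccc1)(c1ccccc1)C(C)(C)C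
F4 | step 17 | (3S,4R,6S)-1-{[tert-butyl(diphenyl)silyl]oxy}-6-[(4S)-2,2-dimethyl-1,3-dioxolan-4-yl]-4-ethyl-6-hydroperoxyoctan-3-yl methanesulfonate | CC1(C)OC[C@H](O1)[C@](OO)(CC)C[C@@H](CC)[C@@H](OS(C)(=O)=O)CCO[Si](c1ccccc1)(c1ccccc1)C(C)(C)C
F5 | step 17 | tert-butyl(2-{(3R,4R,6S)-6-[(4S)-2,2-dimethyl-1,3-dioxolan-4-yl]-4,6-diethyl-1,2-dioxan-3-yl}ethoxy)diphenylsilane | CC1(C)OC[C@H](O1)[C@]2(CC)C[C@@H](CC)[C@@H](CCO[Si](c3ccccc3)(c3ccccc3)C(C)(C)C)OO2
F6 | step 22 | tert-butyl{2-[(3R,4R,6S)-6-(2,2-dichloroethenyl)-4,6-diethyl-1,2-dioxan-3-yl]ethoxy}diphenylsilane | ClC(Cl)=C[C@]1(CC)C[C@@H](CC)[C@@H](CCO[Si](c2ccccc2)(c2ccccc2)C(C)(C)C)OO1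
F7 | step 22 | tert-butyl(2-{(3R,4R,6S)-6-[(1Z,4S)-2-chloro-4-ethyloct-1-en-1-yl]-4,6-diethyl-1,2-dioxan-3-yl}ethoxy)diphenylsilane | CCCC[C@H](CC)C/C(Cl)=C/[C@]1(CC)C[C@@H](CC)[C@@H](CCO[Si](c2ccccc2)(c2ccccc2)C(C)(C)C)OO1
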